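**Plan**

- Retrosynthesis: the two isopropyl ethers (O7, O2') and the 8-O-methyl group are removed first, which leaves a 5,8-hydroquinone. Ring A is then cut at C4a–C5, unravelling it to a 4-hydroxy-3-isopropoxycyclobutenone on C8a of a 2-aryl-4-pyranone. The C8–C8a bond is cut next (pyranonyllithium plus isopropyl semisquarate), and ring C last at C2–C3 and O1–C8a (aroyl chloride plus the enolate of 4-methoxybut-3-en-2-one).
- Enabling feature: in ring A, C5–OH and C8–OMe are para, the C7 oxygen sits beside C8 and C6 carries H. This is the sequence C1(=O)/C2(H)/C3(OR)/C4(OH) of a semisquarate adduct, so the four-membered ring maps atom for atom onto C5–C6–C7–C8.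
- Forward order: ring B is bought, ring C (the pyranone) is built on it, the cyclobutenone is attached at the future C8a, and ring A arises last by thermal ring expansion. Methylation and dealkylation finish the synthesis.
- Stereochemistry: the target is achiral. The carbinol centres of 10 and 13 and C4a of 15 form as racemates and are destroyed on the way.

Key step: step 8

**Route**

Step 1
Reactants: 1 2-hydroxy-4,5-dimethoxybenzaldehyde
Product: 2 2-isopropoxy-4,5-dimethoxybenzaldehyde
Conditions: 2-bromopropane, K2CO3, DMF, 60 °C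
Reagents that add atoms: 2-bromopropane, CC(C)Br
Why: Williamson ether synthesis, in which the phenoxide formed by K2CO3 in DMF is alkylated by the secondary bromide while the aldehyde stays inert.

Step 2
Reactants: 2 2-isopropoxy-4,5-dimethoxybenzaldehyde
Product: 3 2-isopropoxy-4,5-dimethoxybenzoic acid
Conditions: NaClO2, NaH2PO4, 2-methyl-2-butene, t-BuOH/H2O, rt
Reagents that add atoms: sodium chlorite, [Na+].[O-]Cl=O
Why: Pinnick oxidation takes the aryl aldehyde to the acid, and 2-methyl-2-butene scavenges the hypochlorous acid that would otherwise chlorinate the electron-rich ring.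

Step 3
Reactants: 3 2-isopropoxy-4,5-dimethoxybenzoic acid
Product: 4 2-isopropoxy-4,5-dimethoxybenzoyl chloride
Conditions: (COCl)2, cat. DMF, CH2Cl2, 0 °C to rt; evaporated and used crude
Reagents that add atoms: oxalyl chloride, O=C(Cl)C(=O)Cl
Why: Acid chloride formation through the chloroiminium (Vilsmeier-type) intermediate runs at room temperature, where the aryl alkyl ethers are untouched.

Step 4
Reactants: 4 2-isopropoxy-4,5-dimethoxybenzoyl chloride; 5 (E)-4-methoxybut-3-en-2-one
Product: 8 2-(2-isopropoxy-4,5-dimethoxyphenyl)-4H-pyran-4-one, via lithium dienolate of the enone 6 (not isolated), via 5-methoxypent-4-ene-1,3-dione 7 (not isolated)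
Conditions: 5 (2 equiv), LiN(SiMe3)2 (2 equiv), THF, −78 °C; then 4, −78 to 0 °C; solvent exchange, CF3CO2H, CH2Cl2, rt
Reagents that add atoms: none
Why: Claisen-type C-acylation of the kinetic dienolate 6 gives diketone 7 (taken up as its salt by the second equivalent of 6), and acid then closes ring C by conjugate addition of the enol oxygen to the β-methoxy enone with loss of methanol, a standard 4-pyranone synthesis.

Step 5
Reactants: 9 diisopropyl squarate
Product: 10 4-hydroxy-2,3-diisopropoxycyclobut-2-en-1-one (racemic)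
Conditions: LiAlH(OtBu)3 (1.05 equiv), THF, −78 to 0 °C; aqueous work-up
Reagents that add atoms: none
Why: Chemoselective carbonyl reduction, in which the bulky hydride adds once to one of the two equivalent carbonyl groups and stops at the alkoxide, giving a racemic carbinol whose stereocentre disappears in step 6.

Step 6
Reactants: 10 4-hydroxy-2,3-diisopropoxycyclobut-2-en-1-one
Product: 11 3-isopropoxycyclobut-3-ene-1,2-dione (isopropyl semisquarate)
Conditions: conc. aq. HCl (cat.), CH2Cl2, rt
Reagents that add atoms: water, O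
Why: Acid-mediated allylic transposition of a squarate adduct, in which ionisation of the carbinol gives an alkoxy-stabilised cyclobutenyl cation that is hydrated at C2 and loses isopropanol, leaving the enedione with H on C4.

Step 7
Reactants: 8 2-(2-isopropoxy-4,5-dimethoxyphenyl)-4H-pyran-4-one; 11 3-isopropoxycyclobut-3-ene-1,2-dione
Product: 13 4-hydroxy-3-isopropoxy-4-[6-(2-isopropoxy-4,5-dimethoxyphenyl)-4-oxo-4H-pyran-2-yl]cyclobut-2-en-1-one (racemic), via 6-lithiopyranone 12 (not isolated)
Conditions: lithium 2,2,6,6-tetramethylpiperidide (from 2,2,6,6-tetramethylpiperidine + n-BuLi, 1.05 equiv), THF, −78 °C, 15 min; cannulated into 11 (1.2 equiv), THF, −78 °C; aq. NH4Cl at −78 °C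
Reagents that add atoms: none
Why: Deprotonative lithiation next to the ring oxygen (the most acidic C–H of a 4-pyranone, as in the C2 lithiation of chromones with this base) followed by 1,2-addition of the vinyllithium to the ketone-like C2 carbonyl of 11, C1=O being a deactivated vinylogous ester; the bulky isopropyl ether is a poor director toward C3 or ring B, and the new carbinol centre is racemic and is destroyed in step 8.

Step 8
Reactants: 13 4-hydroxy-3-isopropoxy-4-[6-(2-isopropoxy-4,5-dimethoxyphenyl)-4-oxo-4H-pyran-2-yl]cyclobut-2-en-1-one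
Product: 16 5,8-dihydroxy-7-isopropoxy-2-(2-isopropoxy-4,5-dimethoxyphenyl)-4H-chromen-4-one, via pyranonyl dienylketene 14 (not isolated), via 4aH-chromene-4,5-dione tautomer 15 (not isolated)
Conditions: degassed p-xylene (0.01 M), reflux (138 °C), Ar
Reagents that add atoms: none
Why: Proposed new method: heating should open the cyclobutenone by conrotatory four-electron cleavage of the C1–C4 bond, the donor hydroxyl rotating outward so that the pyranonyl group lies cis to the ketene in 14. The ketene carbon then bonds to pyranone C5, the nucleophilic α-carbon of the vinylogous ester, in a thermal disrotatory six-electron electrocyclization that closes six-membered ring A (flavone bond C4a–C5) and gives dienone 15. Enolization of 15 is driven by aromatization and by the hydrogen bond of the new 5-hydroxyl to C4=O; it removes the only sp3 centre, so no stereocentre is set. The closest known reaction is the Moore rearrangement of 4-aryl-, 4-alkenyl- and 4-(2-furyl or dihydropyranyl)-4-hydroxycyclobutenones to hydroquinones; a 4-oxopyranyl partner has not been described. The step needs outward torquoselectivity of the hydroxyl and closure on carbon and not on the ring oxygen: the first follows from the donor character of OH, the second from the low nucleophilicity of the pyranone oxygen and from C5 being the only carbon neighbour of the attachment site. Argon and degassed solvent keep the electron-rich hydroquinone from oxidising to the quinone.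

Step 9
Reactants: 16 5,8-dihydroxy-7-isopropoxy-2-(2-isopropoxy-4,5-dimethoxyphenyl)-4H-chromen-4-one
Product: 17 5-hydroxy-7-isopropoxy-8-methoxy-2-(2-isopropoxy-4,5-dimethoxyphenyl)-4H-chromen-4-one
Conditions: MeI (1.2 equiv), K2CO3, degassed acetone, rt, Ar
Reagents that add atoms: iodomethane, CI
Why: Chemoselective Williamson methylation, since the 5-hydroxyl is locked in a hydrogen bond to C4=O and is far less nucleophilic under K2CO3 at room temperature, so one equivalent of iodomethane should alkylate only the free 8-hydroxyl as in classical 8-methoxyflavone syntheses.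

Step 10
Reactants: 17 5-hydroxy-7-isopropoxy-8-methoxy-2-(2-isopropoxy-4,5-dimethoxyphenyl)-4H-chromen-4-one
Product: 18 5,7-dihydroxy-2-(2-hydroxy-4,5-dimethoxyphenyl)-8-methoxy-4H-chromen-4-one
Conditions: BCl3 (1 M in CH2Cl2, 6 equiv), CH2Cl2, −78 to 0 °C; then H2O/MeOH, rt
Reagents that add atoms: none
Why: Lewis acid ether cleavage, in which BCl3 ionises the secondary isopropyl aryl ethers at or below 0 °C to 2-chloropropane and aryl borates while methyl aryl ethers not peri to a carbonyl need more forcing conditions, and aqueous work-up hydrolyses the borates and the 5-O/4-O boron chelate to the target.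

**Compound list**

1 | 2-hydroxy-4,5-dimethoxybenzaldehyde | COc1cc(O)c(C=O)cc1OC | starting material
2 | 2-isopropoxy-4,5-dimethoxybenzaldehyde | COc1cc(OC(C)C)c(C=O)cc1OC | intermediate
3 | 2-isopropoxy-4,5-dimethoxybenzoic acid | COc1cc(OC(C)C)c(C(=O)O)cc1OC | intermediate
4 | 2-isopropoxy-4,5-dimethoxybenzoyl chloride | COc1cc(OC(C)C)c(C(=O)Cl)cc1OC | intermediate
5 | (E)-4-methoxybut-3-en-2-one | CO/C=C/C(C)=O | starting material
6 | lithium (E)-4-methoxybuta-1,3-dien-2-olate | [Li]OC(=C)/C=C/OC | intermediate
7 | (E)-1-(2-isopropoxy-4,5-dimethoxyphenyl)-5-methoxypent-4-ene-1,3-dione | COc1cc(OC(C)C)c(C(=O)CC(=O)/C=C/OC)cc1OC | intermediate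
8 | 2-(2-isopropoxy-4,5-dimethoxyphenyl)-4H-pyran-4-one | COc1cc(OC(C)C)c(-c2cc(=O)cco2)cc1OC | intermediate
9 | diisopropyl squarate (3,4-diisopropoxycyclobut-3-ene-1,2-dione) | CC(C)OC1=C(OC(C)C)C(=O)C1=O | starting material
10 | 4-hydroxy-2,3-diisopropoxycyclobut-2-en-1-one (racemic) | CC(C)OC1=C(OC(C)C)C(O)C1=O | intermediate
11 | 3-isopropoxycyclobut-3-ene-1,2-dione | CC(C)OC1=CC(=O)C1=O | intermediate
12 | 6-lithio-2-(2-isopropoxy-4,5-dimethoxyphenyl)-4H-pyran-4-one | [Li]c1cc(=O)cc(-c2cc(OC)c(OC)cc2OC(C)C)o1 | intermediate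
13 | 4-hydroxy-3-isopropoxy-4-[6-(2-isopropoxy-4,5-dimethoxyphenyl)-4-oxo-4H-pyran-2-yl]cyclobut-2-en-1-one (racemic) | O=C1C=C(OC(C)C)C1(O)c1cc(=O)cc(-c2cc(OC)c(OC)cc2OC(C)C)o1 | intermediate
14 | 4-hydroxy-3-isopropoxy-4-[6-(2-isopropoxy-4,5-dimethoxyphenyl)-4-oxo-4H-pyran-2-yl]buta-1,3-dien-1-one, pyranonyl group cis to the ketenyl carbon | O=C=C/C(OC(C)C)=C(/O)c1cc(=O)cc(-c2cc(OC)c(OC)cc2OC(C)C)o1 | intermediate
15 | 8-hydroxy-7-isopropoxy-2-(2-isopropoxy-4,5-dimethoxyphenyl)-4aH-chromene-4,5-dione (racemic) | O=C1C=C(OC(C)C)C(O)=C2OC(c3cc(OC)c(OC)cc3OC(C)C)=CC(=O)C12 | intermediate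
16 | 5,8-dihydroxy-7-isopropoxy-2-(2-isopropoxy-4,5-dimethoxyphenyl)-4H-chromen-4-one | CC(C)Oc1cc(O)c2c(=O)cc(-c3cc(OC)c(OC)cc3OC(C)C)oc2c1O | intermediate
17 | 5-hydroxy-7-isopropoxy-8-methoxy-2-(2-isopropoxy-4,5-dimethoxyphenyl)-4H-chromen-4-one | CC(C)Oc1cc(O)c2c(=O)cc(-c3cc(OC)c(OC)cc3OC(C)C)oc2c1OC | intermediate
18 | 5,7-dihydroxy-2-(2-hydroxy-4,5-dimethoxyphenyl)-8-methoxy-4H-chromen-4-one | COc1cc(O)c(-c2cc(=O)c3c(O)cc(O)c(OC)c3o2)cc1OC | target

**Summary**

Total step count: 10. Longest linear sequence: 8 steps (steps 1, 2, 3, 4, 7, 8, 9, 10 from aldehyde 1); the squarate branch (steps 5 and 6) joins at step 7.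

Steps most likely to fail:

Step 8 (ring expansion). The hydroxyl may rotate inward on ring opening so that it lactonises the ketene. The ketene may also fail to close on the electron-poor pyranone double bond and be lost to oligomerisation. The fallback abandons the cyclobutenone and closes ring C on a bought ring A by known flavone chemistry. It sets out from acid chloride 4. C-acylation of the polylithiated commercial 2',4',6'-trihydroxyacetophenone (LiN(SiMe3)2 in excess, THF, −78 °C to rt) should give 1-(2-isopropoxy-4,5-dimethoxyphenyl)-3-(2,4,6-trihydroxyphenyl)propane-1,3-dione F1. Cyclodehydration (cat. H2SO4, AcOH, 95 °C) should give 5,7-dihydroxy-2-(2-isopropoxy-4,5-dimethoxyphenyl)-4H-chromen-4-one F2. Alkylation of the unchelated 7-hydroxyl (2-bromopropane, K2CO3, DMF) should give 5-hydroxy-7-isopropoxy-2-(2-isopropoxy-4,5-dimethoxyphenyl)-4H-chromen-4-one F3. Elbs persulfate oxidation para to the 5-hydroxyl (K2S2O8, aq. KOH, pyridine) should give potassium 5-hydroxy-7-isopropoxy-2-(2-isopropoxy-4,5-dimethoxyphenyl)-4-oxo-4H-chromen-8-yl sulfate F4. Hydrolysis of F4 (aq. HCl, Na2SO3, warm) comes back to the route at 16.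

Step 7 (lithiation and addition). Metalation may occur at C3 or on ring B instead of next to the ring oxygen. The lithiated pyranone may add to unmetalated pyranone, or the carbanion may attack the vinylogous ester carbonyl of 11. The fallback separates metalation from the addition and sets out from pyranone 8. Zincation next to the ring oxygen with TMPZnCl·LiCl (THF, rt, as reported for chromones without added Lewis acid) should give 6-(chlorozincio)-2-(2-isopropoxy-4,5-dimethoxyphenyl)-4H-pyran-4-one F5. Iodolysis (I2, THF) should give the isolable 6-iodo-2-(2-isopropoxy-4,5-dimethoxyphenyl)-4H-pyran-4-one F6. Iodine–magnesium exchange (i-PrMgCl·LiCl, THF, −40 °C) should give 6-(chloromagnesio)-2-(2-isopropoxy-4,5-dimethoxyphenyl)-4H-pyran-4-one F7, a less basic nucleophile that is formed in the absence of any C–H acid. Its addition to 11 at −78 °C and quench with aq. NH4Cl comes back to the route at 13.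

Step 9 (selective methylation). Under basic conditions the electron-rich hydroquinone may be oxidised by traces of air to the quinone, and the chelated 5-hydroxyl may be methylated as well. The fallback puts the methyl group on before ring A exists and sets out from carbinol 13. O-methylation of the tertiary hydroxyl (MeI, Ag2O, MeCN, rt, dark) should give 3-isopropoxy-4-methoxy-4-[6-(2-isopropoxy-4,5-dimethoxyphenyl)-4-oxo-4H-pyran-2-yl]cyclobut-2-en-1-one F8. Thermolysis as in step 8 should pass through 3-isopropoxy-4-methoxy-4-[6-(2-isopropoxy-4,5-dimethoxyphenyl)-4-oxo-4H-pyran-2-yl]buta-1,3-dien-1-one F9 (methoxy outward) and 7-isopropoxy-8-methoxy-2-(2-isopropoxy-4,5-dimethoxyphenyl)-4aH-chromene-4,5-dione F10. Enolization of F10 gives the 5-hydroxy-8-methoxy compound directly, so the sequence comes back to the route at 17 without a free hydroquinone.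

**Further compounds**

F1 | step 8 | 1-(2-isopropoxy-4,5-dimethoxyphenyl)-3-(2,4,6-trihydroxyphenyl)propane-1,3-dione | COc1cc(OC(C)C)c(C(=O)CC(=O)c2c(O)cc(O)cc2O)cc1OC
F2 | step 8 | 5,7-dihydroxy-2-(2-isopropoxy-4,5-dimethoxyphenyl)-4H-chromen-4-one | COc1cc(OC(C)C)c(-c2cc(=O)c3c(O)cc(O)cc3o2)cc1OC
F3 | step 8 | 5-hydroxy-7-isopropoxy-2-(2-isopropoxy-4,5-dimethoxyphenyl)-4H-chromen-4-one | COc1cc(OC(C)C)c(-c2cc(=O)c3c(O)cc(OC(C)C)cc3o2)cc1OC
F4 | step 8 | potassium 5-hydroxy-7-isopropoxy-2-(2-isopropoxy-4,5-dimethoxyphenyl)-4-oxo-4H-chromen-8-yl sulfate | COc1cc(OC(C)C)c(-c2cc(=O)c3c(O)cc(OC(C)C)c(OS(=O)(=O)[O-])c3o2)cc1OC.[K+]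
F5 | step 7 | 6-(chlorozincio)-2-(2-isopropoxy-4,5-dimethoxyphenyl)-4H-pyran-4-one | Cl[Zn]c1cc(=O)cc(-c2cc(OC)c(OC)cc2OC(C)C)o1
F6 | step 7 | 6-iodo-2-(2-isopropoxy-4,5-dimethoxyphenyl)-4H-pyran-4-one | Ic1cc(=O)cc(-c2cc(OC)c(OC)cc2OC(C)C)o1
F7 | step 7 | 6-(chloromagnesio)-2-(2-isopropoxy-4,5-dimethoxyphenyl)-4H-pyran-4-one | Cl[Mg]c1cc(=O)cc(-c2cc(OC)c(OC)cc2OC(C)C)o1
F8 | step 9 | 3-isopropoxy-4-methoxy-4-[6-(2-isopropoxy-4,5-dimethoxyphenyl)-4-oxo-4H-pyran-2-yl]cyclobut-2-en-1-one (racemic) | COC1(c2cc(=O)cc(-c3cc(OC)c(OC)cc3OC(C)C)o2)C(=O)C=C1OC(C)C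
F9 | step 9 | 3-isopropoxy-4-methoxy-4-[6-(2-isopropoxy-4,5-dimethoxyphenyl)-4-oxo-4H-pyran-2-yl]buta-1,3-dien-1-one, pyranonyl group cis to the ketenyl carbon | O=C=C/C(OC(C)C)=C(/OC)c1cc(=O)cc(-c2cc(OC)c(OC)cc2OC(C)C)o1
F10 | step 9 | 7-isopropoxy-8-methoxy-2-(2-isopropoxy-4,5-dimethoxyphenyl)-4aH-chromene-4,5-dione (racemic) | O=C1C=C(OC(C)C)C(OC)=C2OC(c3cc(OC)c(OC)cc3OC(C)C)=CC(=O)C12
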